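**Plan**

1. Retrosynthesis, last cut first: the two benzyl ethers on ring B and the methyl ether at C2 of ring A are removed together at the end.
2. Ring A is cut at C2–C3 and C1–C6. Its C3(H)–C4(O-acyl)–C5(H)–C6(CH3) edge is the C3–C6 diene of 4-hydroxy-6-methyl-2-pyrone, so only C1 (CO2CH3) and C2 (O) are missing, and they come from methyl 3-methoxypropiolate.
3. The pyranyl ester is cut at the acyl C–O bond into triacetic acid lactone and the ring B acid chloride, which is atraric acid after chlorination at its one free carbon, benzylation and saponification.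
4. Forward: ring B acid chloride (steps 1–4), O-acylation of the pyrone (step 5), alkyne from methyl 3-methoxyacrylate (steps 6–7), ring A by (4+2) cycloaddition and loss of CO2 (step 8), deprotection (step 9).
5. The target has no stereocentre. The only selectivity to set is the orientation of the alkyne in step 8, which should follow from the matched polarisation of the two partners.

Key step: step 8

Remark: ring B is cited with atraric acid numbering (C1 carboxyl, C2 O, C3 CH3, C4 O, C5 Cl, C6 CH3). Intermediate 9 is expected as a diastereomer mixture and 12 as a racemate (drawn as one enantiomer); both are transient.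

**Route**

Step 1
Reactants: 1 atraric acid (methyl 2,4-dihydroxy-3,6-dimethylbenzoate)
Product: 2 methyl 5-chloro-2,4-dihydroxy-3,6-dimethylbenzoate
Conditions: SO2Cl2 (1.05 equiv), Et2O, 0 °C → rt
Reagents that add atoms: sulfuryl chloride, O=S(=O)(Cl)Cl
Why: Electrophilic aromatic chlorination, in which C5 is the only unsubstituted ring carbon and is activated by both phenols, so one equivalent of reagent should chlorinate there alone.

Step 2
Reactants: 2 methyl 5-chloro-2,4-dihydroxy-3,6-dimethylbenzoate
Product: 3 methyl 2,4-bis(benzyloxy)-5-chloro-3,6-dimethylbenzoate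
Conditions: BnBr (2.5 equiv), K2CO3 (3 equiv), DMF, 60 °C
Reagents that add atoms: benzyl bromide, BrCc1ccccc1
Why: Williamson ether synthesis, which under warm carbonate/DMF conditions should alkylate the free C4 phenol and the hydrogen-bonded C2 phenol alike, giving ethers that tolerate every later step up to the BCl3 cleavage.

Step 3
Reactants: 3 methyl 2,4-bis(benzyloxy)-5-chloro-3,6-dimethylbenzoate
Product: 4 2,4-bis(benzyloxy)-5-chloro-3,6-dimethylbenzoic acid
Conditions: KOH (10 equiv), DMSO/H2O, 90 °C; then aq. HCl, 0 °C
Reagents that add atoms: potassium hydroxide, [K+].[OH-]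
Why: Saponification of a di-ortho-substituted benzoate, for which poorly solvated hydroxide in hot aqueous DMSO is the usual remedy, while benzyl aryl ethers and the unactivated aryl chloride should be inert to base.

Step 4
Reactants: 4 2,4-bis(benzyloxy)-5-chloro-3,6-dimethylbenzoic acid
Product: 5 2,4-bis(benzyloxy)-5-chloro-3,6-dimethylbenzoyl chloride
Conditions: (COCl)2 (1.5 equiv), DMF (cat.), CH2Cl2, 0 °C → rt; evaporated, used crude
Reagents that add atoms: oxalyl chloride, O=C(Cl)C(=O)Cl
Why: Acid chloride formation through the Vilsmeier-type chloroiminium species, mild enough to leave the benzyl ethers untouched.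

Step 5
Reactants: 5 2,4-bis(benzyloxy)-5-chloro-3,6-dimethylbenzoyl chloride, 6 triacetic acid lactone (4-hydroxy-6-methyl-2H-pyran-2-one)
Product: 7 6-methyl-2-oxo-2H-pyran-4-yl 2,4-bis(benzyloxy)-5-chloro-3,6-dimethylbenzoate
Conditions: Et3N (1.5 equiv), CH2Cl2, 0 °C → rt
Reagents that add atoms: none
Why: Kinetic O-acylation of the acidic enolic 4-hydroxyl of the pyrone by an acid chloride, run without a nucleophilic catalyst so that the acyl group should stay on oxygen and not migrate to C3, the two ortho substituents then shielding the new ester.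

Step 6
Reactants: 8 methyl (E)-3-methoxyacrylate
Product: 10 methyl (Z)-2-bromo-3-methoxyacrylate, via dibromo ester 9 (not isolated)
Conditions: Br2 (1.05 equiv), CH2Cl2, 0 °C; then Et3N (1.5 equiv), 0 °C → rt
Reagents that add atoms: bromine, BrBr
Why: Bromine addition to the enol ether double bond followed by amine-induced loss of HBr (the acidic C2 hydrogen and the labile C3 bromide of the α-bromo ether), a standard bromination–dehydrobromination that should give the Z bromide with OCH3 trans to the ester.

Step 7
Reactants: 10 methyl (Z)-2-bromo-3-methoxyacrylate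
Product: 11 methyl 3-methoxypropiolate
Conditions: NaN(SiMe3)2 (1.05 equiv), THF, −78 → −40 °C; AcOH, −78 °C
Reagents that add atoms: none
Why: Anti-dehydrobromination (E2) of a 2-bromovinyl ether to an alkynyl ether, favoured because the C3 hydrogen of the Z isomer lies anti to bromide, with a hindered non-nucleophilic amide at low temperature so that the push-pull alkyne is not attacked.

Step 8
Reactants: 7 6-methyl-2-oxo-2H-pyran-4-yl 2,4-bis(benzyloxy)-5-chloro-3,6-dimethylbenzoate, 11 methyl 3-methoxypropiolate
Product: 13 methyl 4-{[2,4-bis(benzyloxy)-5-chloro-3,6-dimethylbenzoyl]oxy}-2-methoxy-6-methylbenzoate, via bridged lactone 12 (not isolated)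
Conditions: 11 (4 equiv), BHT (cat.), 1,2-dichlorobenzene, 170 °C, sealed tube
Reagents that add atoms: none
Why: Proposed new method: the alkyne should add thermally in a (4+2) sense across C3 and C6 of the pyrone to give the 2-oxabicyclo[2.2.2]octadienone 12, which cannot persist at 170 °C and expels CO2 by cycloreversion to leave the benzene ring. The closest known reaction type is the Diels–Alder reaction of 4-alkoxy-6-methyl-2-pyrones with acetylenic esters followed by loss of CO2; a 3-alkoxypropiolate has not been used as the 2π partner, nor a 4-aroyloxy pyrone with it. Ring A is closed intermolecularly by a suprafacial cycloaddition that forms C2–C3 and C1–C6 at once, four ring carbons coming from the pyrone and two from the alkyne, and the cycloreversion then only removes the lactone bridge. No stereocentre is created in 13, since the two bridgehead centres of racemic 12 vanish on aromatisation. The selectivity needed is the orientation of the alkyne: pyrone C3, the nucleophilic carbon next to the acyloxy-bearing C4, should bond to the electrophilic methoxy-bearing alkyne carbon (the β-carbon of the ynoate) and C6 to the ester-bearing carbon, so the donor and acceptor ends of both partners agree and place OCH3 at C2 and CO2CH3 at C1 beside the C6 methyl. The methyl ynol ether has no β-hydrogen and so cannot collapse to a ketene by retro-ene reaction on heating, and the di-ortho-substituted aroyl ester is shielded against acyl transfer.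

Step 9
Reactants: 13 methyl 4-{[2,4-bis(benzyloxy)-5-chloro-3,6-dimethylbenzoyl]oxy}-2-methoxy-6-methylbenzoate
Product: 14 methyl 4-[(5-chloro-2,4-dihydroxy-3,6-dimethylbenzoyl)oxy]-2-hydroxy-6-methylbenzoate (CNP0171762.0)
Conditions: BCl3 (8 equiv), C6HMe5 (6 equiv), CH2Cl2, −78 → 0 °C; then H2O
Reagents that add atoms: none
Why: Lewis acid ether cleavage, in which BCl3 should remove both benzyl groups (the benzyl cation being trapped by pentamethylbenzene) and, by chelation to the neighbouring ester carbonyl, the C2 methyl ether of ring A, while the methyl ester, the depside ester and the aryl chloride should survive at or below 0 °C.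

**Compound list**

1 | atraric acid, methyl 2,4-dihydroxy-3,6-dimethylbenzoate | COC(=O)c1c(C)cc(O)c(C)c1O | starting material
2 | methyl 5-chloro-2,4-dihydroxy-3,6-dimethylbenzoate | COC(=O)c1c(C)c(Cl)c(O)c(C)c1O | intermediate
3 | methyl 2,4-bis(benzyloxy)-5-chloro-3,6-dimethylbenzoate | COC(=O)c1c(C)c(Cl)c(OCc2ccccc2)c(C)c1OCc1ccccc1 | intermediate
4 | 2,4-bis(benzyloxy)-5-chloro-3,6-dimethylbenzoic acid | OC(=O)c1c(C)c(Cl)c(OCc2ccccc2)c(C)c1OCc1ccccc1 | intermediate
5 | 2,4-bis(benzyloxy)-5-chloro-3,6-dimethylbenzoyl chloride | ClC(=O)c1c(C)c(Cl)c(OCc2ccccc2)c(C)c1OCc1ccccc1 | intermediate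
6 | triacetic acid lactone, 4-hydroxy-6-methyl-2H-pyran-2-one | Cc1cc(O)cc(=O)o1 | starting material
7 | 6-methyl-2-oxo-2H-pyran-4-yl 2,4-bis(benzyloxy)-5-chloro-3,6-dimethylbenzoate | Cc1cc(OC(=O)c2c(C)c(Cl)c(OCc3ccccc3)c(C)c2OCc2ccccc2)cc(=O)o1 | intermediate
8 | methyl (E)-3-methoxyacrylate | CO/C=C/C(=O)OC | starting material
9 | methyl 2,3-dibromo-3-methoxypropanoate (mixture of diastereomers, racemic) | COC(Br)C(Br)C(=O)OC | intermediate
10 | methyl (Z)-2-bromo-3-methoxyacrylate | CO/C=C(\Br)C(=O)OC | intermediate
11 | methyl 3-methoxypropiolate | COC#CC(=O)OC | intermediate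
12 | methyl 5-{[2,4-bis(benzyloxy)-5-chloro-3,6-dimethylbenzoyl]oxy}-8-methoxy-1-methyl-3-oxo-2-oxabicyclo[2.2.2]octa-5,7-diene-7-carboxylate (racemic, one enantiomer drawn) | C[C@]12OC(=O)[C@H](C(OC(=O)c3c(C)c(Cl)c(OCc4ccccc4)c(C)c3OCc3ccccc3)=C1)C(OC)=C2C(=O)OC | intermediate
13 | methyl 4-{[2,4-bis(benzyloxy)-5-chloro-3,6-dimethylbenzoyl]oxy}-2-methoxy-6-methylbenzoate | COC(=O)c1c(C)cc(OC(=O)c2c(C)c(Cl)c(OCc3ccccc3)c(C)c2OCc2ccccc2)cc1OC | intermediate
14 | methyl 4-[(5-chloro-2,4-dihydroxy-3,6-dimethylbenzoyl)oxy]-2-hydroxy-6-methylbenzoate | COC(=O)c1c(C)cc(OC(=O)c2c(C)c(Cl)c(O)c(C)c2O)cc1O | target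

**Step count**

Total: 9 steps. Longest linear sequence: 7 steps (1, 2, 3, 4, 5, 8, 9). The alkyne branch (steps 6 and 7) joins at step 8.

**Steps most likely to fail**

Step 8 (new method). The push-pull alkyne may oligomerise faster than it adds to the only moderately electron-rich pyrone. The pyranyl ester may also shed its acyl group at 170 °C, and steric repulsion between the ester and the C6 methyl may erode the orientation. The fallback uses known depside chemistry and sets out from acid chloride 5. It is coupled with commercial methyl orsellinate (methyl 2,4-dihydroxy-6-methylbenzoate, COC(=O)c1c(C)cc(O)cc1O) under Et3N in CH2Cl2 at 0 °C. The free C4 hydroxyl should react while the C2 hydroxyl is held in a hydrogen bond to the ester, giving methyl 4-{[2,4-bis(benzyloxy)-5-chloro-3,6-dimethylbenzoyl]oxy}-2-hydroxy-6-methylbenzoate F1. BCl3 with pentamethylbenzene in CH2Cl2 at −78 °C then removes the two benzyl groups, and the fallback comes back to the route at 14.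

Step 7. The amide base may add to the newly formed ynoate or fail to remove the vinylic hydrogen at low temperature, and the alkyne may hydrate during work-up. The fallback sets out from bromide 10 and postpones the loss of HBr until after the cycloaddition, so that the free alkyne is never handled. Pyrone ester 7 is heated with 10 and 2,6-di-tert-butylpyridine in mesitylene at 170–180 °C (or first pressed at 12 kbar and then heated). The cycloadduct, methyl 5-{[2,4-bis(benzyloxy)-5-chloro-3,6-dimethylbenzoyl]oxy}-7-bromo-8-methoxy-1-methyl-3-oxo-2-oxabicyclo[2.2.2]oct-5-ene-7-carboxylate F2, should lose CO2 to methyl 4-{[2,4-bis(benzyloxy)-5-chloro-3,6-dimethylbenzoyl]oxy}-1-bromo-6-methoxy-2-methylcyclohexa-2,4-diene-1-carboxylate F3. In F3 the bromine-bearing carbon has no hydrogen, so methanol cannot be lost and aromatisation can occur only by loss of HBr (bromine and the neighbouring hydrogen are trans). The fallback comes back to the route at 13.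

Step 5. Acylation by the di-ortho-substituted acid chloride may be slow, which would let the acyl group migrate from oxygen to C3 of the pyrone or let the product hydrolyse during purification. The fallback sets out from lactone 6 and forms the depside ester only after ring A exists; its cycloaddition uses the known 4-alkoxy pyrone diene class but still depends on the untested alkyne 11. Benzylation of 6 (BnBr, K2CO3, acetone, reflux) gives 4-(benzyloxy)-6-methyl-2H-pyran-2-one F4. Heating F4 with alkyne 11 as in step 8 should give, through the bridged lactone methyl 5-(benzyloxy)-8-methoxy-1-methyl-3-oxo-2-oxabicyclo[2.2.2]octa-5,7-diene-7-carboxylate F5, the arene methyl 4-(benzyloxy)-2-methoxy-6-methylbenzoate F6. Hydrogenolysis (H2, Pd/C, EtOAc) frees the phenol methyl 4-hydroxy-2-methoxy-6-methylbenzoate F7, which is acylated with acid chloride 5 (Et3N, DMAP, CH2Cl2). The fallback comes back to the route at 13.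

**Further compounds**

F1 | step 8 | methyl 4-{[2,4-bis(benzyloxy)-5-chloro-3,6-dimethylbenzoyl]oxy}-2-hydroxy-6-methylbenzoate | COC(=O)c1c(C)cc(OC(=O)c2c(C)c(Cl)c(OCc3ccccc3)c(C)c2OCc2ccccc2)cc1O
F2 | step 7 | methyl 5-{[2,4-bis(benzyloxy)-5-chloro-3,6-dimethylbenzoyl]oxy}-7-bromo-8-methoxy-1-methyl-3-oxo-2-oxabicyclo[2.2.2]oct-5-ene-7-carboxylate (racemic, Br and OCH3 cis, endo/exo mixture) | CC12OC(=O)C(C(OC(=O)c3c(C)c(Cl)c(OCc4ccccc4)c(C)c3OCc3ccccc3)=C1)[C@@H](OC)[C@]2(Br)C(=O)OC
F3 | step 7 | methyl 4-{[2,4-bis(benzyloxy)-5-chloro-3,6-dimethylbenzoyl]oxy}-1-bromo-6-methoxy-2-methylcyclohexa-2,4-diene-1-carboxylate (racemic, Br and OCH3 cis) | COC(=O)[C@]1(Br)C(C)=CC(OC(=O)c2c(C)c(Cl)c(OCc3ccccc3)c(C)c2OCc2ccccc2)=C[C@H]1OC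
F4 | step 5 | 4-(benzyloxy)-6-methyl-2H-pyran-2-one | Cc1cc(OCc2ccccc2)cc(=O)o1
F5 | step 5 | methyl 5-(benzyloxy)-8-methoxy-1-methyl-3-oxo-2-oxabicyclo[2.2.2]octa-5,7-diene-7-carboxylate (racemic, one enantiomer drawn) | C[C@]12OC(=O)[C@H](C(OCc3ccccc3)=C1)C(OC)=C2C(=O)OC
F6 | step 5 | methyl 4-(benzyloxy)-2-methoxy-6-methylbenzoate | COC(=O)c1c(C)cc(OCc2ccccc2)cc1OC
F7 | step 5 | methyl 4-hydroxy-2-methoxy-6-methylbenzoate | COC(=O)c1c(C)cc(O)cc1OC
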